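Numbering: C1 ring ketone, C2/C3 ring CH2, C4 quaternary carbon, C5 ring CH, C6/C7 cyclopropane CH, C11 CMe2, C8–C10 butanone chain, C9′ benzylic CH.
Cuts, in retrosynthetic order: three phenol O–H (kept as O–CH3) and two aryl–CHO bonds; C8=C9 (Wittig); C7–C11 and C6–C11 (2-diazopropane); C6=C7 (metathesis); C1–C2 (hydroacylation); C4–C5 (Ireland–Claisen); C4–CH3 (cuprate); C9′–CH2 (enolate alkylation).
Enabling feature: in the cis-1,2-disubstituted cyclopropane ring C6–C7–C11, C7 carries C8 and C6 carries C5, the neighbour of oxygenated C1. O, C8, C7, C6, C5 and C1 can therefore be closed to a six-membered lactone ring cis-fused to the cyclopentane ring, in which C6=C7 must be Z, is electron-poor and has one open face.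
Forward order: open chain (C9′, then the Z-alkene, then C4/C5), cyclopentane ring, lactone ring, cyclopropane ring. The lactone ring is then opened by reduction, the chain is extended by C9–C10–CH3, and the arene is formylated and deprotected last.
Stereochemistry: C9′ comes from (R)-4-benzyloxazolidinone. C4 follows from C9′ by A(1,3)-controlled face selection, and C5 from the chair transition state of the sigmatropic step. The temporary C1–O centre comes from hydride attack anti to the vinyl group, and C6/C7 from addition to the convex face of the bicyclic lactone.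

Key step: step 18

Assumption: the target SMILES reads 4R,5R,6R,7R,9′S in the numbering above, and all descriptors below refer to that numbering or to the systematic name given.

Step 1
Reactants: 1 (2,4,6-trimethoxyphenyl)acetic acid; 2 (R)-4-benzyl-1,3-oxazolidin-2-one
Product: 4 (R)-4-benzyl-3-[(2,4,6-trimethoxyphenyl)acetyl]-1,3-oxazolidin-2-one, via mixed pivalic anhydride 3 (not isolated)
Conditions: t-BuCOCl, Et3N, THF, −20 °C; then 2, LiCl, −20 °C to rt
Reagents that add atoms: none
Why: N-Acylation of an Evans oxazolidinone through the mixed anhydride, with LiCl activating the neutral carbamate, loads the arylacetic acid without a strong base and creates no stereocentre.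

Step 2
Reactants: 4 N-(arylacetyl)oxazolidinone
Product: 6 (R)-4-benzyl-3-[(2R)-4-methyl-2-(2,4,6-trimethoxyphenyl)pent-4-enoyl]-1,3-oxazolidin-2-one, via sodium Z-enolate 5 (not isolated)
Conditions: NaN(SiMe3)2, THF, −78 °C; CH2=C(CH3)CH2Br, −78 to −40 °C
Reagents that add atoms: 3-bromo-2-methylprop-1-ene, C=C(C)CBr
Why: In this Evans asymmetric alkylation the chelated Z-enolate is shielded on one face by the benzyl group, so the allylic bromide (chosen because isobutyl halides are too sluggish for imide enolates) enters from the other face and sets C9′.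

Step 3
Reactants: 6 methallylated imide
Product: 7 (R)-4-benzyl-3-[(2R)-4-methyl-2-(2,4,6-trimethoxyphenyl)pentanoyl]-1,3-oxazolidin-2-one
Conditions: H2 (1 atm), Pd/C, EtOAc, rt
Reagents that add atoms: none
Why: Heterogeneous catalytic hydrogenation saturates the unhindered 1,1-disubstituted alkene to the isobutyl group and leaves arene, imide and C9′ untouched.

Step 4
Reactants: 7 isobutyl imide
Product: 8 (2R)-4-methyl-2-(2,4,6-trimethoxyphenyl)pentan-1-ol
Conditions: LiBH4, H2O (1 equiv), Et2O, 0 °C
Reagents that add atoms: none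
Why: Reductive cleavage of an N-acyl oxazolidinone with LiBH4 attacks the exocyclic carbonyl, gives the primary alcohol without enolising C9′ and returns the auxiliary.

Step 5
Reactants: 8 primary alcohol
Product: 9 (2R)-4-methyl-2-(2,4,6-trimethoxyphenyl)pentanal
Conditions: Dess–Martin periodinane, pyridine, CH2Cl2, 0 °C; used crude
Reagents that add atoms: none
Why: The Dess–Martin oxidation runs close to neutrality, and the twisted, electron-rich aryl group lowers the acidity of C9′–H, so the α-aryl aldehyde should keep its configuration if it is not chromatographed.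

Step 6
Reactants: 9 α-aryl aldehyde
Product: 10 2-[(3S)-1,1-dibromo-5-methylhex-1-en-3-yl]-1,3,5-trimethoxybenzene
Conditions: CBr4, PPh3, Zn, CH2Cl2, rt (ylide preformed); then 9, 0 °C to rt
Reagents that add atoms: carbon tetrabromide, BrC(Br)(Br)Br
Why: The dibromoolefination stage of the Corey–Fuchs sequence, run with the ylide preformed over zinc, is base-free and leaves no bromophosphonium salt that could brominate the arene or epimerise C9′.

Step 7
Reactants: 10 dibromoalkene
Product: 12 methyl (4S)-6-methyl-4-(2,4,6-trimethoxyphenyl)hept-2-ynoate, via lithium acetylide 11 (not isolated)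
Conditions: n-BuLi (2.1 equiv), THF, −78 °C; ClCO2Me, −78 to 0 °C
Reagents that add atoms: methyl chloroformate, COC(=O)Cl
Why: In the second Corey–Fuchs stage, bromine–lithium exchange, 1,2-shift and deprotonation give the acetylide, which is acylated in the same flask, the exchange at −78 °C being far faster than lithiation of the arene.

Step 8
Reactants: 12 ynoate
Product: 13 methyl (2Z,4S)-3,6-dimethyl-4-(2,4,6-trimethoxyphenyl)hept-2-enoate
Conditions: Me2CuLi (from MeLi, CuI), THF, −78 °C; aq NH4Cl at −78 °C
Reagents that add atoms: lithium dimethylcuprate, [Li+].C[Cu-]C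
Why: Syn-carbocupration of a 2-ynoate, with protonation at −78 °C before the alkenylcuprate can isomerise through its allenolate, places CH3 cis to H and hence C9′ cis to the ester, which is the Z-alkene.

Step 9
Reactants: 13 Z-enoate
Product: 14 (2Z,4S)-3,6-dimethyl-4-(2,4,6-trimethoxyphenyl)hept-2-en-1-ol
Conditions: i-Bu2AlH (2.5 equiv), CH2Cl2, −78 °C
Reagents that add atoms: none
Why: The 1,2-reduction of an α,β-unsaturated ester with i-Bu2AlH gives the allylic alcohol with the alkene geometry retained.

Step 10
Reactants: 14 Z-allylic alcohol; 15 but-3-enoic acid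
Product: 16 (2Z,4S)-3,6-dimethyl-4-(2,4,6-trimethoxyphenyl)hept-2-en-1-yl but-3-enoate
Conditions: DCC, DMAP (5 mol %), CH2Cl2, 0 °C
Reagents that add atoms: none
Why: A Steglich esterification at 0 °C with little DMAP couples the primary allylic alcohol faster than the β,γ-double bond of the acid moves into conjugation.

Step 11
Reactants: 16 Z-allylic but-3-enoate
Product: 19 (2R,3R)-2-ethenyl-3-methyl-3-[(1S)-3-methyl-1-(2,4,6-trimethoxyphenyl)butyl]pent-4-en-1-ol, via E-silyl ketene acetal 17 (not isolated), via trimethylsilyl ester 18 (not isolated)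
Conditions: Me3SiCl, LiN(iPr)2 (internal quench), THF, −78 °C, then 60 °C; evaporate; LiAlH4, Et2O, 0 °C
Reagents that add atoms: none
Why: This is an Ireland–Claisen rearrangement followed by hydride reduction of the silyl ester, in which kinetic enolisation in THF gives the E-ketene acetal, A(1,3) strain in the Z-alkene holds C9′–H in the alkene plane toward C2 so that C5 bonds to the C4 face opposite the aryl group (C4 R), the chair transition state places the C5 vinyl group on the side of the C4 methyl group (C5 R), and the moderate temperature keeps the new 1,5-diene from a Cope rearrangement.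

Step 12
Reactants: 19 divinyl alcohol
Product: 20 (2R,3R)-2-ethenyl-3-methyl-3-[(1S)-3-methyl-1-(2,4,6-trimethoxyphenyl)butyl]pent-4-enal
Conditions: Dess–Martin periodinane, pyridine, CH2Cl2, 0 °C
Reagents that add atoms: none
Why: The buffered Dess–Martin oxidation gives the β,γ-unsaturated aldehyde without base or acid strong enough to conjugate the C5 vinyl group or to epimerise C5.

Step 13
Reactants: 20 4-pentenal
Product: 21 (2R,3R)-2-ethenyl-3-methyl-3-[(1S)-3-methyl-1-(2,4,6-trimethoxyphenyl)butyl]cyclopentan-1-one
Conditions: [Rh(nbd)(dppe)]BF4 (5 mol %, activated with H2), acetone, rt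
Reagents that add atoms: none
Why: In this intramolecular hydroacylation of a 4-pentenal by a cationic diphosphine complex of monovalent rhodium, C1–H oxidative addition, hydride insertion into the C2=C3 vinyl group and reductive elimination from the six-membered acyl rhodacycle form C1–C2, the 3,3-disubstitution favours closure over decarbonylation, and the C5 vinyl group could only lead to a strained four-membered ketone.

Step 14
Reactants: 21 2-vinylcyclopentanone
Product: 22 (1S,2R,3R)-2-ethenyl-3-methyl-3-[(1S)-3-methyl-1-(2,4,6-trimethoxyphenyl)butyl]cyclopentan-1-ol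
Conditions: LiBH(s-Bu)3, THF, −78 °C; then NaOH, H2O2, 0 °C
Reagents that add atoms: none
Why: In this diastereoselective ketone reduction the bulky trialkylborohydride reaches C1 from the face opposite the adjacent C5 vinyl group and the pseudoaxial C4 methyl group, which places the C1 oxygen cis to C6 (C1 S).

Step 15
Reactants: 22 cis-2-vinylcyclopentanol; 23 acryloyl chloride
Product: 24 (1S,2R,3R)-2-ethenyl-3-methyl-3-[(1S)-3-methyl-1-(2,4,6-trimethoxyphenyl)butyl]cyclopentyl prop-2-enoate
Conditions: Et3N, DMAP (cat.), CH2Cl2, 0 °C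
Reagents that add atoms: none
Why: DMAP-catalysed O-acylation of a secondary alcohol with an acid chloride is routine and touches no stereocentre.

Step 16
Reactants: 24 acrylate
Product: 25 cis-fused pentenolide (4aR,5R,7aS)-5-methyl-5-[(1S)-3-methyl-1-(2,4,6-trimethoxyphenyl)butyl]-4a,5,6,7-tetrahydrocyclopenta[b]pyran-2(7aH)-one
Conditions: second-generation Grubbs catalyst RuCl2(=CHPh)(PCy3)(H2IMes) (5 mol %), CH2Cl2 (2 mM), reflux
Reagents that add atoms: none
Why: Ring-closing metathesis of an acrylate with a vicinal cis vinyl group is the standard entry to 5,6-dihydropyran-2-ones, is driven by loss of ethene, and can give only the Z C6=C7 bond in the six-membered ring.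

Step 17
Reactants: 26 acetone hydrazone
Product: 27 2-diazopropane (ethereal solution)
Conditions: HgO, KOH (cat.) in EtOH, Et2O, rt, reduced pressure, co-distilled into a −78 °C trap
Reagents that add atoms: none
Why: Base-catalysed dehydrogenation of a hydrazone with HgO is the standard preparation of 2-diazopropane, which is used at once because it decays within hours at 0 °C.

Step 18
Reactants: 25 cis-fused pentenolide; 27 2-diazopropane
Product: 29 cyclopropane-fused tricyclic δ-lactone, via 1-pyrazoline 28 (not isolated)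
Conditions: 27 (excess, added in portions), Et2O/CH2Cl2, −20 to 0 °C, dark; evaporate cold; hν (medium-pressure Hg lamp, Pyrex), Ph2CO (sensitiser), toluene, 0 °C
Reagents that add atoms: none
Why: 2-Diazopropane is a nucleophilic 1,3-dipole that adds suprafacially and in concert to the electron-poor C6=C7 bond, with its carbon C11 bonding to the β-carbon C6 and its terminal nitrogen to the α-carbon C7, so the five-membered pyrazoline ring of 28 closes by intermolecular (3+2) cycloaddition. Sensitised excitation of the azo group then breaks both C–N bonds, N2 leaves, and the C7/C11 1,3-diradical recombines, so the three-membered ring closes through C7–C11 by radical–radical coupling, a ring contraction from five to three atoms. The closest known reaction type is the addition of 2-diazopropane to butenolides and pentenolides followed by photolysis of the 1-pyrazolines, the classical route to lactones of the cis-caronic and cis-chrysanthemic series. C6 is fixed by face selection, because the dipole can reach only the convex face of the cis-fused bicycle, where H1 and H5 stand, anti to the C5–C4 bond and away from the C4 methyl group that lies under the concave face; C7 follows from the suprafacial addition and, after loss of N2, from the lactone ring, which allows only cis closure of the bicyclo[4.1.0] unit. The step needs regioselectivity, secured by the polarisation of the enoate, and chemoselectivity, secured because neither acid nor metal carbene meets the electron-rich arene. It also needs the 2-pyrazoline tautomer to be avoided, which cold, neutral, dark handling and immediate irradiation secure.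

Step 19
Reactants: 29 cyclopropane-fused lactone
Product: 30 diol (C1–OH and C8–OH)
Conditions: LiAlH4, THF, 0 °C to rt
Reagents that add atoms: none
Why: LiAlH4 reduction of a lactone gives the 1,5-diol and spares the unactivated cyclopropane and the aryl ethers.

Step 20
Reactants: 30 diol
Product: 32 keto aldehyde (C1 ketone and C8 aldehyde), via bis(alkoxysulfonium) dichloride 31 (not isolated)
Conditions: (COCl)2, DMSO, CH2Cl2, −78 °C; Et3N, −78 to 0 °C
Reagents that add atoms: none
Why: In the Swern oxidation both hydroxyl groups become alkoxysulfonium ions before base is added, so no hydroxy aldehyde can close to a lactol and be oxidised back to 29, while the cyclopropyl C7–H does not enolise and C5 already holds its more stable orientation trans to the C9′ substituent.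

Step 21
Reactants: 32 keto aldehyde
Product: 33 E-enone (C8=C9 conjugated to the C10 ketone)
Conditions: Ph3P=CHC(O)CH3, toluene, 60 °C
Reagents that add atoms: 1-(triphenyl-λ5-phosphanylidene)propan-2-one, CC(=O)C=P(c1ccccc1)(c1ccccc1)c1ccccc1
Why: A Wittig olefination with a stabilised ylide takes the aldehyde but not the hindered cyclopentanone, gives the E-enone, and is neutral enough to leave the cis-cyclopropane and C5 unchanged.

Step 22
Reactants: 33 E-enone
Product: 34 diketone tri-O-methyl ether
Conditions: [(Ph3P)CuH]6, H2O, toluene, rt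
Reagents that add atoms: none
Why: In conjugate reduction with the hexameric phosphine copper hydride a polar hydride is delivered to C8 and water protonates the copper enolate, so no radical arises next to the cyclopropane, the isolated ketone is not reduced, and the neutral medium avoids aldol reaction between the two ketones.

Step 23
Reactants: 34 diketone tri-O-methyl ether
Product: 35 3′,5′-diformyl tri-O-methyl ether
Conditions: Cl2CHOMe (6 equiv), TiCl4 (8 equiv), CH2Cl2, −78 to −10 °C; ice water
Reagents that add atoms: dichloromethyl methyl ether, COC(Cl)Cl; water, O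
Why: In the Rieche formylation the two free ring positions, each flanked by two methoxy groups, are by far the most nucleophilic sites, so excess reagent formylates both, while the ketones merely bind TiCl4 and the low temperature protects the cyclopropane.

Step 24
Reactants: 35 diformyl tri-O-methyl ether
Product: 36 macrocarpal N
Conditions: BCl3 (6 equiv), CH2Cl2, −78 to 0 °C; H2O
Reagents that add atoms: none
Why: In this chelation-assisted aryl methyl ether cleavage each of the three methoxy groups is ortho to a formyl group, so boron binds the carbonyl oxygen and chloride removes the methyl group at low temperature, conditions that the cyclopropane, both ketones and all five stereocentres should survive.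

Compound list
1 | (2,4,6-trimethoxyphenyl)acetic acid | COc1cc(OC)c(CC(=O)O)c(OC)c1 | starting material
2 | (R)-4-benzyl-1,3-oxazolidin-2-one | O=C1N[C@H](Cc2ccccc2)CO1 | starting material
3 | (2,4,6-trimethoxyphenyl)acetic pivalic anhydride | CC(C)(C)C(=O)OC(=O)Cc1c(OC)cc(OC)cc1OC | intermediate
4 | (R)-4-benzyl-3-[(2,4,6-trimethoxyphenyl)acetyl]-1,3-oxazolidin-2-one | O=C1OC[C@@H](Cc2ccccc2)N1C(=O)Cc1c(OC)cc(OC)cc1OC | intermediate
5 | sodium Z-enolate of 4 (O− and aryl cis) | [Na+].[O-]/C(=C\c1c(OC)cc(OC)cc1OC)N1C(=O)OC[C@H]1Cc1ccccc1 | intermediate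
6 | (R)-4-benzyl-3-[(2R)-4-methyl-2-(2,4,6-trimethoxyphenyl)pent-4-enoyl]-1,3-oxazolidin-2-one | O=C1OC[C@@H](Cc2ccccc2)N1C(=O)[C@H](CC(C)=C)c1c(OC)cc(OC)cc1OC | intermediate
7 | (R)-4-benzyl-3-[(2R)-4-methyl-2-(2,4,6-trimethoxyphenyl)pentanoyl]-1,3-oxazolidin-2-one | O=C1OC[C@@H](Cc2ccccc2)N1C(=O)[C@H](CC(C)C)c1c(OC)cc(OC)cc1OC | intermediate
8 | (2R)-4-methyl-2-(2,4,6-trimethoxyphenyl)pentan-1-ol | OC[C@H](CC(C)C)c1c(OC)cc(OC)cc1OC | intermediate
9 | (2R)-4-methyl-2-(2,4,6-trimethoxyphenyl)pentanal | O=C[C@H](CC(C)C)c1c(OC)cc(OC)cc1OC | intermediate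
10 | 2-[(3S)-1,1-dibromo-5-methylhex-1-en-3-yl]-1,3,5-trimethoxybenzene | BrC(Br)=C[C@H](CC(C)C)c1c(OC)cc(OC)cc1OC | intermediate
11 | lithium (3S)-5-methyl-3-(2,4,6-trimethoxyphenyl)hex-1-yn-1-ide | [Li+].[C-]#C[C@H](CC(C)C)c1c(OC)cc(OC)cc1OC | intermediate
12 | methyl (4S)-6-methyl-4-(2,4,6-trimethoxyphenyl)hept-2-ynoate | COC(=O)C#C[C@H](CC(C)C)c1c(OC)cc(OC)cc1OC | intermediate
13 | methyl (2Z,4S)-3,6-dimethyl-4-(2,4,6-trimethoxyphenyl)hept-2-enoate | COC(=O)/C=C(/C)[C@H](CC(C)C)c1c(OC)cc(OC)cc1OC | intermediate
14 | (2Z,4S)-3,6-dimethyl-4-(2,4,6-trimethoxyphenyl)hept-2-en-1-ol | OC/C=C(/C)[C@H](CC(C)C)c1c(OC)cc(OC)cc1OC | intermediate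
15 | but-3-enoic acid | C=CCC(=O)O | starting material
16 | (2Z,4S)-3,6-dimethyl-4-(2,4,6-trimethoxyphenyl)hept-2-en-1-yl but-3-enoate | C=CCC(=O)OC/C=C(/C)[C@H](CC(C)C)c1c(OC)cc(OC)cc1OC | intermediate
17 | E-trimethylsilyl ketene acetal of 16 (vinyl trans to OSiMe3) | C=C/C=C(/O[Si](C)(C)C)OC/C=C(/C)[C@H](CC(C)C)c1c(OC)cc(OC)cc1OC | intermediate
18 | trimethylsilyl (2R,3R)-2-ethenyl-3-methyl-3-[(1S)-3-methyl-1-(2,4,6-trimethoxyphenyl)butyl]pent-4-enoate | C[Si](C)(C)OC(=O)[C@H](C=C)[C@](C)(C=C)[C@H](CC(C)C)c1c(OC)cc(OC)cc1OC | intermediate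
19 | (2R,3R)-2-ethenyl-3-methyl-3-[(1S)-3-methyl-1-(2,4,6-trimethoxyphenyl)butyl]pent-4-en-1-ol | OC[C@H](C=C)[C@](C)(C=C)[C@H](CC(C)C)c1c(OC)cc(OC)cc1OC | intermediate
20 | (2R,3R)-2-ethenyl-3-methyl-3-[(1S)-3-methyl-1-(2,4,6-trimethoxyphenyl)butyl]pent-4-enal | O=C[C@H](C=C)[C@](C)(C=C)[C@H](CC(C)C)c1c(OC)cc(OC)cc1OC | intermediate
21 | (2R,3R)-2-ethenyl-3-methyl-3-[(1S)-3-methyl-1-(2,4,6-trimethoxyphenyl)butyl]cyclopentan-1-one (vinyl cis to CH3, trans to the C9′ group) | C=C[C@H]1C(=O)CC[C@]1(C)[C@H](CC(C)C)c1c(OC)cc(OC)cc1OC | intermediate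
22 | (1S,2R,3R)-2-ethenyl-3-methyl-3-[(1S)-3-methyl-1-(2,4,6-trimethoxyphenyl)butyl]cyclopentan-1-ol (OH cis to vinyl) | C=C[C@H]1[C@@H](O)CC[C@]1(C)[C@H](CC(C)C)c1c(OC)cc(OC)cc1OC | intermediate
23 | acryloyl chloride | C=CC(=O)Cl | starting material
24 | (1S,2R,3R)-2-ethenyl-3-methyl-3-[(1S)-3-methyl-1-(2,4,6-trimethoxyphenyl)butyl]cyclopentyl prop-2-enoate | C=C[C@H]1[C@@H](OC(=O)C=C)CC[C@]1(C)[C@H](CC(C)C)c1c(OC)cc(OC)cc1OC | intermediate
25 | cis-fused pentenolide, (4aR,5R,7aS)-5-methyl-5-[(1S)-3-methyl-1-(2,4,6-trimethoxyphenyl)butyl]-4a,5,6,7-tetrahydrocyclopenta[b]pyran-2(7aH)-one | O=C1C=C[C@H]2[C@@H](O1)CC[C@]2(C)[C@H](CC(C)C)c1c(OC)cc(OC)cc1OC | intermediate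
26 | acetone hydrazone | CC(C)=NN | starting material
27 | 2-diazopropane | CC(C)=[N+]=[N-] | intermediate
28 | 1-pyrazoline: C11(CH3)2–N=N bridge on the H5 face of 25, C11 on C6 and N on C7 (C1 S, C4 R, C5 R, C6 S, C7 S, C9′ S) | O=C1[C@H]2N=NC(C)(C)[C@H]2[C@H]3[C@@H](O1)CC[C@]3(C)[C@H](CC(C)C)c1c(OC)cc(OC)cc1OC | intermediate
29 | cyclopropane-fused tricyclic δ-lactone: C11(CH3)2 bridging C6 and C7 on the H5 face (C1 S, C4 R, C5 R, C6 S, C7 R, C9′ S) | O=C1[C@@H]2[C@@H](C2(C)C)[C@H]2[C@@H](O1)CC[C@]2(C)[C@H](CC(C)C)c1c(OC)cc(OC)cc1OC | intermediate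
30 | diol: cis-cyclopropane with CH2OH on C7 and the 2-hydroxycyclopentyl group on C6 (C1 S, C4 R, C5 R, C6 R, C7 R, C9′ S) | OC[C@@H]1[C@H]([C@H]2[C@@H](O)CC[C@]2(C)[C@H](CC(C)C)c2c(OC)cc(OC)cc2OC)C1(C)C | intermediate
31 | bis(dimethylalkoxysulfonium) dichloride of 30 | C[S+](C)OC[C@@H]1[C@H]([C@H]2[C@@H](O[S+](C)C)CC[C@]2(C)[C@H](CC(C)C)c2c(OC)cc(OC)cc2OC)C1(C)C.[Cl-].[Cl-] | intermediate
32 | keto aldehyde: cis-cyclopropanecarbaldehyde (C8) with the 2-oxocyclopentyl group on C6 (4R,5R,6R,7R,9′S) | O=C[C@@H]1[C@H]([C@H]2C(=O)CC[C@]2(C)[C@H](CC(C)C)c2c(OC)cc(OC)cc2OC)C1(C)C | intermediate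
33 | E-enone: (E)-4-cyclopropylbut-3-en-2-one side chain on C7 (4R,5R,6R,7R,9′S) | CC(=O)/C=C/[C@@H]1[C@H]([C@H]2C(=O)CC[C@]2(C)[C@H](CC(C)C)c2c(OC)cc(OC)cc2OC)C1(C)C | intermediate
34 | deformyl macrocarpal N tri-O-methyl ether (4R,5R,6R,7R,9′S) | CC(=O)CC[C@@H]1[C@H]([C@H]2C(=O)CC[C@]2(C)[C@H](CC(C)C)c2c(OC)cc(OC)cc2OC)C1(C)C | intermediate
35 | macrocarpal N tri-O-methyl ether (4R,5R,6R,7R,9′S) | CC(=O)CC[C@@H]1[C@H]([C@H]2C(=O)CC[C@]2(C)[C@H](CC(C)C)c2c(OC)c(C=O)c(OC)c(C=O)c2OC)C1(C)C | intermediate
36 | macrocarpal N (4R,5R,6R,7R,9′S) | CC(=O)CC[C@@H]1[C@H]([C@H]2C(=O)CC[C@]2(C)[C@H](CC(C)C)c2c(O)c(C=O)c(O)c(C=O)c2O)C1(C)C | target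

Total step count: 24.
Longest linear sequence: 23 steps (steps 1–16 and 18–24, from 1). Step 17 is a one-step side branch.

Steps most likely to fail

**Step 18.**
- What may go wrong: the cycloaddition at the hindered β-carbon C6 may be slower than the decay of 2-diazopropane. The 1-pyrazoline may tautomerise to the conjugated 2-pyrazoline. A hydrogen shift in the diradical may compete with ring closure.
- Fallback: it sets out from 25 and replaces the cycloaddition and photolysis by a Michael-initiated ring closure with diphenylsulfonium isopropylide. The ylide is made from isopropyldiphenylsulfonium tetrafluoroborate and LiN(iPr)2 in DME at −78 °C.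
- The ylide carbon adds to C6 on the same convex face. The lactone enolate then displaces diphenyl sulfide at C11 and closes C7–C11.
- The sequence comes back to the route at 29 and forms no compound outside the list (entry F0).

**Step 11.**
- What may go wrong: the dienolate of 16 may slip back into the conjugated crotonate or be silylated with mixed geometry. The heating that the congested C4–C5 bond formation needs may also push the 3,4-divinyl product through a Cope rearrangement.
- Fallback: it sets out from 14 and carries the C5 vinyl group in masked form.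
- γ-Butyrolactone is opened with PhSeNa (from PhSeSePh and NaBH4, DMF, heat) to 4-(phenylselanyl)butanoic acid F1.
- Steglich coupling of F1 with 14 gives the 4-(phenylselanyl)butanoate ester F2.
- F2 has a simple saturated enolate. It undergoes the same Ireland–Claisen and LiAlH4 sequence, under the same A(1,3) and chair control, to give the 2-[2-(phenylselanyl)ethyl]pentenol F3.
- Oxidation with H2O2 and pyridine at 0 °C gives the selenoxide F4. This eliminates at room temperature to unveil the vinyl group, and the route is rejoined at 19.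

**Step 13.**
- What may go wrong: rhodium hydride may isomerise the C5 vinyl group into conjugation, or the hindered aldehyde may decarbonylate, faster than the ring closes.
- Fallback: it sets out from 20 and closes the five-membered ring by metathesis instead.
- Vinylmagnesium bromide adds to the aldehyde to give the bis-allylic alcohol F5, as a mixture at the carbinol carbon.
- Dess–Martin oxidation gives the vinyl ketone F6.
- Ring-closing metathesis with the second-generation Grubbs catalyst joins the enone vinyl group to the C4 vinyl group and gives the 5-vinylcyclopent-2-enone F7. The C5 vinyl group could only form four-membered rings.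
- Conjugate reduction of F7 with [(Ph3P)CuH]6 rejoins the route at 21.

Further compounds
F0 | step 18 | none | none
F1 | step 11 | 4-(phenylselanyl)butanoic acid | O=C(O)CCC[Se]c1ccccc1
F2 | step 11 | (2Z,4S)-3,6-dimethyl-4-(2,4,6-trimethoxyphenyl)hept-2-en-1-yl 4-(phenylselanyl)butanoate | O=C(CCC[Se]c1ccccc1)OC/C=C(/C)[C@H](CC(C)C)c1c(OC)cc(OC)cc1OC
F3 | step 11 | (2R,3R)-3-methyl-3-[(1S)-3-methyl-1-(2,4,6-trimethoxyphenyl)butyl]-2-[2-(phenylselanyl)ethyl]pent-4-en-1-ol | OC[C@H](CC[Se]c1ccccc1)[C@](C)(C=C)[C@H](CC(C)C)c1c(OC)cc(OC)cc1OC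
F4 | step 11 | selenoxide of F3 | OC[C@H](CC[Se](=O)c1ccccc1)[C@](C)(C=C)[C@H](CC(C)C)c1c(OC)cc(OC)cc1OC
F5 | step 13 | (4R,5R)-4-ethenyl-5-methyl-5-[(1S)-3-methyl-1-(2,4,6-trimethoxyphenyl)butyl]hepta-1,6-dien-3-ol (both C3 epimers) | C=CC(O)[C@H](C=C)[C@](C)(C=C)[C@H](CC(C)C)c1c(OC)cc(OC)cc1OC
F6 | step 13 | (4R,5R)-4-ethenyl-5-methyl-5-[(1S)-3-methyl-1-(2,4,6-trimethoxyphenyl)butyl]hepta-1,6-dien-3-one | C=CC(=O)[C@H](C=C)[C@](C)(C=C)[C@H](CC(C)C)c1c(OC)cc(OC)cc1OC
F7 | step 13 | (4R,5R)-5-ethenyl-4-methyl-4-[(1S)-3-methyl-1-(2,4,6-trimethoxyphenyl)butyl]cyclopent-2-en-1-one | C=C[C@H]1C(=O)C=C[C@]1(C)[C@H](CC(C)C)c1c(OC)cc(OC)cc1OC
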